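## Structural features

The target, 2-(3,4-dimethoxyphenyl)-7-hydroxy-5,6,8-trimethoxy-4H-chromen-4-one, is a flavone. Benzo ring A is fused along C4a–C8a to the 4-pyranone ring C, which carries the 3,4-dimethoxyphenyl ring B on C2 through the C2–C1' bond. There is no stereocentre, so the problem is purely one of substitution pattern. Ring A bears no hydrogen: C5, C6 and C8 carry methoxy groups, C7 a free hydroxyl, C8a the ring oxygen O1 and C4a the C4 carbonyl, so five neighbouring carbons (C5 to C8a) are oxygenated. The real difficulty is O7, which must be the only unmethylated oxygen among four on a hexasubstituted benzene. A late selective demethylation cannot be relied on, because Lewis acids attack first the C5 methoxy group chelated to the C4 carbonyl. Fragile points are that C5 methyl ether, the very electron-rich ring A (easily oxidized to quinones) and, during reductive deprotection, the C2=C3 bond. The key step exploits the unbroken run of oxygens from C5 to C8a: C8a, C6, C7 and C8 come from the four carbons of a squarate-derived cyclobutenone in which each oxygen already carries its final group (benzyl on the future O7), and C4a and C5 come from an alkoxyalkyne, so ring A is formed with O7 marked from the start and C4a as its single CH.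

## Logic of the disconnections

20 ⇒ 19. The O7–H bond is traced back to an O7–CH2Ph bond. The cut is made there because a benzyl label is orthogonal to the three O–CH3 bonds and lets O7 be carried as a distinct oxygen through the whole route. Nothing is gained in skeleton, but the problem of selective demethylation disappears. The forward step must cleave O–CH2Ph without reducing C2=C3.

19 ⇒ 17 (through 18). The O1–C2 bond is cut and two hydrogens are returned to C2 and C3. Ring C opens to an acyclic enone whose phenolic oxygen is already in place. One ring is removed. The forward oxidative closure must spare the benzyl ether and the C5 methyl ether.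

17 ⇒ 14 + 15 (through 16). The C2=C3 bond (the enone C=C) is cut. This separates ring B as a commercial aldehyde and leaves a methyl ketone on ring A. The route becomes convergent. The ketone must enolize and condense despite two ortho substituents.

14 ⇒ 13. The C4a–C4 bond is cut. C4a is the only CH of 13 and is ortho to its hydroxyl, so no regiochemical question arises. The demand is an acylation mild enough for the benzyl ether.

13 ⇒ 5 + 8 (through 9, 10, 11 and 12). The bonds C8a–C4a, C5–C6 and C8–C8a are cut. A hexasubstituted benzene with five oxygens becomes a four-membered ring with three oxygens plus a two-carbon alkyne, each oxygen already assigned. The demand is that the ketene from 5 be captured by 8 faster than it reverts, dimerizes or acylates the product, with the alkyne CH bonding to the ketene carbon.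

5 ⇒ 3 + 4. The C3–O bond of the vinylogous ester is cut. C3 is the only carbon of 3 that is β to the carbonyl, so the one oxygen that must differ (the future O7) sits on the one electrophilic carbon. The demand is an alkoxy exchange that does not open the strained ring.

3 ⇒ 2 ⇒ 1. The O–CH3 bond at C4 and then the C4–H bond are cut. Since 1 is symmetrical, reduction of either carbonyl gives the same product. Both forward steps must run under near-neutral conditions because 2 rearranges in acid.

8 ⇒ 6 (through 7). The triple bond is traced back to a chloroacetal by two eliminations. This gives a cheap C2 unit with the methoxy group in place. The demand lies in handling a volatile product.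

## Other disconnections considered

Alternative 1: The cut is the C2=C3 bond of ring C. In the forward sense the acylmethylenephosphorane A2 (ring A ketone with a Ph3P=CH–CO side chain and a 3,4-dimethoxybenzoate on the neighbouring phenol oxygen) is heated in toluene. The ylide carbon (future C3) adds to the ester carbonyl (future C2) and Ph3PO is expelled to give the benzyl-protected flavone A1, which is the same compound as 19.
- In favour: the closure is neutral and non-oxidative, produces no HI, and cannot go wrong regiochemically. Because ring A is fully substituted, side-chain halogenation on the way to A2 cannot stray onto the ring.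
- Against: it closes only ring C and leaves the pentaoxygenated ring A with its marked O7 unsolved, so 13 and 14 would still be needed. A2 requires halogenation, phosphonium salt formation, deprotonation and O-aroylation of a di-ortho-substituted phenol (with F8) in competition with C-acylation of the ylide. Ester carbonyls are sluggish Wittig acceptors, and Ph3PO is heavy waste.
- Comparison: on mechanism this alternative is the better precedented, since its key step belongs to an established class while step 5 of the chosen plan does not. On structure it addresses the easy ring. On step economy it needs about four operations from 14 to A1, against two in the chosen plan. It is the equal of the chosen plan in ending at the same protected flavone and the same final deprotection.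

Alternative 2: The cut removes C3, breaking C2–C3 and C3–C4, so ring C contracts to the benzofuranone A5, used as its silyl enol ether A4. In the forward sense dichlorocarbene (CHCl3, KOt-Bu) adds to the enol-ether double bond of A4, and the dichlorocyclopropane opens with loss of chloride and the silyl group to the 3-chloroflavone A3.
- In favour: the enol ether is the kind of electron-rich alkene that dichlorocarbene prefers. The C3 chlorine could in principle be removed in the same hydrogenolysis that removes the benzyl group, so the end game need not be longer.
- Against: ring A must again come from elsewhere (A5 would be built from 13). A chlorine is introduced that the target lacks. The strongly basic carbene conditions endanger the silyl enol ether, and ring B is an electron-rich arene open to carbene attack. The ring expansion of a 3-silyloxybenzofuran is itself without close precedent.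
- Comparison: on mechanism both plans rest on an untested key step, so they are equals in risk class, but the chosen one spends its risk on the hard part of the structure. On step economy A5 → A4 → A3 → dechlorination is longer than steps 6 to 8.

Alternative 3: The cut is O1–C8a. The precursor is the 1,3-diketone A7, whose ring A carries two equivalent bromines ortho to the acyl group. CuI with K2CO3 and 1,10-phenanthroline in DMF couples the enol oxygen with one of them to give the 5-bromoflavone A6, and a second copper-mediated methoxylation of C5–Br would lead to 19.
- In favour: ring A derives from the symmetrical, cheap syringic acid A8. The future O7 lies on the symmetry axis, so it is differentiated without any effort and no pentaoxygenated phenol is needed. The two bromines are homotopic, so the desymmetrizing closure has no selectivity problem. Every reaction type involved is known, and the remaining C5–Br is activated by the ortho carbonyl.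
- Against: acylating the enolate of ketone A9 with a benzoyl unit flanked by two bromines (to make A7) is sterically severe. Copper conditions invite hydrodebromination and C-arylation. Two bromines are introduced only to be replaced.
- Comparison: on reliability this alternative is the better plan, since it needs no new reaction. On step economy it is about equal (roughly seven to eight steps against nine). The chosen plan is better in atom economy (step 5 loses no atom and uses no halogen or copper) and in building ring A with all five oxygens assigned in one operation.

Key step: step 5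

Remark on the chemistry: atom mapping of step 5 confirms that the structures of 5, 8 and 13 are mutually consistent (C1 of 5 → C8a, C2 → C6, C3 → C7, C4 → C8; CH of 8 → C4a, C–OMe of 8 → C5), so no structure needed correction.

Design choices for the precursor pair:
- The C4 oxygen of 5 is methylated before the thermolysis, because a free hydroxyl would trap the ketene.
- The benzyloxy group is introduced last, when only one vinylogous-ester carbon exists, so the exchange is site-specific.
- Compound 8 has no β-hydrogen and cannot fragment by a retro-ene path at the reaction temperature.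

Assumption: 2, 3 and 5 (and the transient 10, 12, 16 and 18) are racemic, which is of no consequence because the target has no stereocentre.

## Route

Step 1
Reactants: 1 dimethyl squarate (3,4-dimethoxycyclobut-3-ene-1,2-dione)
Product: 2 4-hydroxy-2,3-dimethoxycyclobut-2-en-1-one (racemic)
Conditions: LiAlH(Ot-Bu)3 (1.05 equiv), THF, −78 to −40 °C; aq. potassium sodium tartrate work-up
Reagents that add atoms: none
Why: Mono-reduction of a squarate ester by 1,2-hydride addition with a bulky, mild hydride; the two carbonyls are equivalent, and the product is a less electrophilic vinylogous ester, so it should not be reduced further at low temperature. The new C4 centre forms as the racemate and is erased in step 5; the neutral work-up avoids acid-induced rearrangement.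

Step 2
Reactants: 2 4-hydroxy-2,3-dimethoxycyclobut-2-en-1-one (racemic)
Product: 3 2,3,4-trimethoxycyclobut-2-en-1-one (racemic)
Conditions: MeI, Ag2O, 4 Å MS, MeCN, rt, dark
Reagents that add atoms: iodomethane, CI
Why: Purdie methylation (O-alkylation promoted by Ag2O) runs under near-neutral conditions that the acid- and base-sensitive hydroxycyclobutenone should tolerate. It installs the future C8 methoxy group and removes the hydroxyl that would otherwise capture the ketene in step 5.

Step 3
Reactants: 3 2,3,4-trimethoxycyclobut-2-en-1-one (racemic); 4 benzyl alcohol
Product: 5 3-(benzyloxy)-2,4-dimethoxycyclobut-2-en-1-one (racemic)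
Conditions: 4 (5 equiv), NaH (10 mol %), 5 Å MS, THF, 0 °C to rt
Reagents that add atoms: none
Why: Alkoxide-catalysed exchange at a vinylogous ester by conjugate addition–elimination; C3 is the only carbon β to the carbonyl, so only its methoxy group can be replaced. The excess of 4 and uptake of methanol by the sieves shift the equilibrium, and C4–H is not acidic because its enolate would be a cyclobutadiene.

Step 4
Reactants: 6 chloroacetaldehyde dimethyl acetal (2-chloro-1,1-dimethoxyethane)
Product: 8 methoxyethyne, via sodium methoxyethynide 7 (not isolated)
Conditions: NaNH2 (3 equiv), liq. NH3, −33 °C; then cold aq. NaCl, distil into toluene at −78 °C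
Reagents that add atoms: none
Why: Twofold base-induced elimination (loss of methanol and of HCl) is the standard route to 1-alkoxyalkynes; the third equivalent of amide holds the product as its sodium salt until cold hydrolysis. The alkyne (bp about 23 °C) is kept as a cold toluene solution and used at once.

Step 5
Reactants: 5 3-(benzyloxy)-2,4-dimethoxycyclobut-2-en-1-one (racemic); 8 methoxyethyne
Product: 13 3-(benzyloxy)-2,4,5-trimethoxyphenol, via vinylketene 9 (not isolated), via vinylcyclobutenone 10 (not isolated), via dienylketene 11 (not isolated), via cyclohexadienone 12 (not isolated)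
Conditions: 8 (3 equiv), toluene, sealed tube, 80 to 110 °C; then K2CO3, MeOH, rt
Reagents that add atoms: none
Why: Proposed new method: heating should open 5 by a four-electron conrotatory process (C1–C4 cleavage, the C4 methoxy group turning outward) to the trialkoxyvinylketene 9, whose electrophilic ketene carbon is attacked by the nucleophilic CH carbon of 8 in a (2+2) cycloaddition that gives the vinylcyclobutenone 10 and forms the future C8a–C4a and C5–C6 bonds. A second four-electron opening of 10, in which the methoxy group on the quaternary carbon again rotates outward and so turns the alkenyl arm inward, gives the (3Z)-dienylketene 11. Ring A is then closed by a thermal six-electron disrotatory electrocyclization of 11 (future C8–C8a bond) to the cyclohexadienone 12, which tautomerizes irreversibly to 13; the four-membered ring of 10 is only a transient product of the (2+2) step. The closest known reaction type is the Danheiser benzannulation of alkyl- and aryl-substituted cyclobutenones with alkoxyalkynes, which gives resorcinol monoethers by the same cascade; what is new is the 2,3,4-trialkoxy substitution. No stereocentre is created in the product: the centres of 5, 10 and 12 all vanish on aromatization. The selectivity needed is the regiochemistry of the ketene–alkyne step, and it is secured by the polarization of the ynol ether, whose oxygen makes the terminal CH the nucleophile that pairs with the ketene carbonyl carbon; this puts the alkyne methoxy meta to the new hydroxyl and leaves the CH ortho to it. The open doubt is the lowered electrophilicity of a ketene bearing three donor oxygens, which is met by an excess of the alkyne in a closed vessel. The final K2CO3/MeOH treatment frees any product phenol that has been acylated by 9.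

Step 6
Reactants: 13 3-(benzyloxy)-2,4,5-trimethoxyphenol
Product: 14 1-[4-(benzyloxy)-2-hydroxy-3,5,6-trimethoxyphenyl]ethan-1-one
Conditions: Ac2O, BF3·OEt2, AcOH, 60 °C; then K2CO3, MeOH, rt
Reagents that add atoms: acetic anhydride, CC(=O)OC(C)=O
Why: Friedel–Crafts C-acetylation (direct, or O-acetylation followed by Fries shift) at the only unsubstituted ring carbon, which is ortho to the hydroxyl and strongly activated, so no regioisomer is possible. The moderate temperature is chosen to spare the benzyl ether, and the methanolysis removes any O-acetyl group.

Step 7
Reactants: 14 1-[4-(benzyloxy)-2-hydroxy-3,5,6-trimethoxyphenyl]ethan-1-one; 15 3,4-dimethoxybenzaldehyde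
Product: 17 (E)-1-[4-(benzyloxy)-2-hydroxy-3,5,6-trimethoxyphenyl]-3-(3,4-dimethoxyphenyl)prop-2-en-1-one, via aldol 16 (not isolated)
Conditions: KOH (aq. 50%), EtOH, rt
Reagents that add atoms: none
Why: Claisen–Schmidt condensation: the methyl ketone enolate adds to the non-enolizable aldehyde and the aldol loses water by E1cB elimination to the thermodynamically favoured (E)-enone. All ethers are inert to hydroxide.

Step 8
Reactants: 17 (E)-1-[4-(benzyloxy)-2-hydroxy-3,5,6-trimethoxyphenyl]-3-(3,4-dimethoxyphenyl)prop-2-en-1-one
Product: 19 7-(benzyloxy)-2-(3,4-dimethoxyphenyl)-5,6,8-trimethoxy-4H-chromen-4-one, via flavanone 18 (not isolated)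
Conditions: I2 (10 mol %), DMSO, 130 °C; aq. Na2S2O3 work-up
Reagents that add atoms: none
Why: Iodine-catalysed oxidative cyclization of a 2'-hydroxychalcone, a standard flavone synthesis: oxa-Michael closure forms O1–C2, iodine dehydrogenates C2–C3, and DMSO reoxidizes HI to iodine. The catalytic loading keeps HI low, so the benzyl and C5 methyl ethers should survive.

Step 9
Reactants: 19 7-(benzyloxy)-2-(3,4-dimethoxyphenyl)-5,6,8-trimethoxy-4H-chromen-4-one
Product: 20 2-(3,4-dimethoxyphenyl)-7-hydroxy-5,6,8-trimethoxy-4H-chromen-4-one
Conditions: H2 (1 atm), 10% Pd/C, EtOAc–MeOH, rt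
Reagents that add atoms: none
Why: Catalytic hydrogenolysis of an aryl benzyl ether. The methyl ethers and the cross-conjugated C2=C3 bond of the pyranone should not be reduced at ambient pressure and temperature, so O7 alone is unmasked.

## Compound list

1 | dimethyl squarate (3,4-dimethoxycyclobut-3-ene-1,2-dione) | COC1=C(OC)C(=O)C1=O | starting material
2 | 4-hydroxy-2,3-dimethoxycyclobut-2-en-1-one (racemic) | COC1=C(OC)C(O)C1=O | intermediate
3 | 2,3,4-trimethoxycyclobut-2-en-1-one (racemic) | COC1=C(OC)C(OC)C1=O | intermediate
4 | benzyl alcohol | OCc1ccccc1 | starting material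
5 | 3-(benzyloxy)-2,4-dimethoxycyclobut-2-en-1-one (racemic) | O=C1C(OC)=C(OCc2ccccc2)C1OC | intermediate
6 | chloroacetaldehyde dimethyl acetal (2-chloro-1,1-dimethoxyethane) | COC(CCl)OC | starting material
7 | sodium methoxyethynide | [Na+].[C-]#COC | intermediate
8 | methoxyethyne | COC#C | intermediate
9 | (3Z)-3-(benzyloxy)-2,4-dimethoxybuta-1,3-dien-1-one (vinylketene) | O=C=C(OC)/C(OCc1ccccc1)=C/OC | intermediate
10 | 4-[(Z)-1-(benzyloxy)-2-methoxyethenyl]-3,4-dimethoxycyclobut-2-en-1-one (racemic; vinylcyclobutenone) | O=C1C=C(OC)C1(OC)/C(OCc2ccccc2)=C/OC | intermediate
11 | (3Z,5Z)-5-(benzyloxy)-3,4,6-trimethoxyhexa-1,3,5-trien-1-one (dienylketene) | O=C=C/C(OC)=C(OC)\C(OCc1ccccc1)=C\OC | intermediate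
12 | 5-(benzyloxy)-3,4,6-trimethoxycyclohexa-2,4-dien-1-one (racemic; cyclohexadienone) | O=C1C=C(OC)C(OC)=C(OCc2ccccc2)C1OC | intermediate
13 | 3-(benzyloxy)-2,4,5-trimethoxyphenol | Oc1cc(OC)c(OC)c(OCc2ccccc2)c1OC | intermediate
14 | 1-[4-(benzyloxy)-2-hydroxy-3,5,6-trimethoxyphenyl]ethan-1-one | CC(=O)c1c(O)c(OC)c(OCc2ccccc2)c(OC)c1OC | intermediate
15 | 3,4-dimethoxybenzaldehyde | COc1ccc(C=O)cc1OC | starting material
16 | 1-[4-(benzyloxy)-2-hydroxy-3,5,6-trimethoxyphenyl]-3-(3,4-dimethoxyphenyl)-3-hydroxypropan-1-one (racemic; aldol) | COc1ccc(C(O)CC(=O)c2c(O)c(OC)c(OCc3ccccc3)c(OC)c2OC)cc1OC | intermediate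
17 | (E)-1-[4-(benzyloxy)-2-hydroxy-3,5,6-trimethoxyphenyl]-3-(3,4-dimethoxyphenyl)prop-2-en-1-one | COc1ccc(/C=C/C(=O)c2c(O)c(OC)c(OCc3ccccc3)c(OC)c2OC)cc1OC | intermediate
18 | 7-(benzyloxy)-2-(3,4-dimethoxyphenyl)-5,6,8-trimethoxy-2,3-dihydro-4H-chromen-4-one (racemic; flavanone) | COc1ccc(C2CC(=O)c3c(OC)c(OC)c(OCc4ccccc4)c(OC)c3O2)cc1OC | intermediate
19 | 7-(benzyloxy)-2-(3,4-dimethoxyphenyl)-5,6,8-trimethoxy-4H-chromen-4-one | COc1ccc(-c2cc(=O)c3c(OC)c(OC)c(OCc4ccccc4)c(OC)c3o2)cc1OC | intermediate
20 | 2-(3,4-dimethoxyphenyl)-7-hydroxy-5,6,8-trimethoxy-4H-chromen-4-one | COc1ccc(-c2cc(=O)c3c(OC)c(OC)c(O)c(OC)c3o2)cc1OC | target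

## Step count and least certain steps

Total: 9 steps. Longest linear sequence: 8 steps (steps 1, 2, 3, 5, 6, 7, 8 and 9 from 1); step 4 is a one-step branch.

Step 5 (key step). The likely failure is poor capture of the ketene by the alkyne: three donor oxygens lower the electrophilicity of the ketene carbon, so reversion to 5, ketene self-condensation or acylation of the product phenol could outrun the (2+2) step, and the volatile alkyne may be lost or polymerize. The fallback builds ring A by known arene chemistry. It sets out from benzyl alcohol 4, which would etherify commercial 2,6-dimethoxyphenol F1 under Mitsunobu conditions (PPh3, DIAD, THF) to 2-(benzyloxy)-1,3-dimethoxybenzene F2. Two equivalents of NBS in MeCN should brominate both positions that are ortho to one methoxy group and para to the other, giving the symmetrical 3-(benzyloxy)-1,5-dibromo-2,4-dimethoxybenzene F3. A single bromine–lithium exchange (n-BuLi, 1 equiv, THF, −78 °C), then B(OMe)3 and H2O2/NaOH, would give 3-(benzyloxy)-5-bromo-2,4-dimethoxyphenol F4. Ullmann methoxylation of the remaining bromide (NaOMe, CuBr, DMF–MeOH, 110 °C) would return to the route at 13. The symmetry of F3 replaces the regiochemical control of the cycloaddition.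

Step 3. The likely failure is ring cleavage by 1,2-addition of alkoxide to the strained carbonyl, or an exchange that stalls at equilibrium. The fallback makes the replacement irreversible. It sets out from 3, whose vinylogous ester would be hydrolysed (LiOH, THF–H2O, 0 °C, then careful acidification) to the vinylogous acid 3-hydroxy-2,4-dimethoxycyclobut-2-en-1-one F5. Mitsunobu O-benzylation of F5 with 4 (PPh3, DIAD, THF) would return to the route at 5. Because the enolate of F5 is symmetrical, alkylation at either oxygen gives the same constitution.

Step 6. The likely failure is loss of the benzyl protecting group by Lewis-acid acetolysis (the benzyloxy group is twisted out of the ring plane by its two neighbours), or incomplete acylation at a flanked position. The fallback avoids Lewis acid altogether. It sets out from 13, which would be protected (MOMCl, i-Pr2NEt, CH2Cl2) as 3-(benzyloxy)-1,2,4-trimethoxy-5-(methoxymethoxy)benzene F6. Directed ortho-lithiation at the only ring CH (n-BuLi, THF, −78 to 0 °C) and quenching with N-methoxy-N-methylacetamide would give 1-[4-(benzyloxy)-3,5,6-trimethoxy-2-(methoxymethoxy)phenyl]ethan-1-one F7. HCl in MeOH would remove the acetal and return to the route at 14.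

Step 8. The likely failure is acid-promoted loss of the C5 methyl or the benzyl group by HI at 130 °C, or a dehydrogenation that stops at the flavanone stage. The fallback closes ring C without an oxidant and bypasses step 7 as well. It sets out from 14, which would be O-acylated with 3,4-dimethoxybenzoyl chloride F8 (pyridine) to 2-acetyl-5-(benzyloxy)-3,4,6-trimethoxyphenyl 3,4-dimethoxybenzoate F9. Baker–Venkataraman acyl shift (KOH, pyridine, 50 °C) would give 1-[4-(benzyloxy)-2-hydroxy-3,5,6-trimethoxyphenyl]-3-(3,4-dimethoxyphenyl)propane-1,3-dione F10. Cyclodehydration (cat. TsOH, toluene, reflux) would return to the route at 19.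

## Further compounds

F1 | step 5 | 2,6-dimethoxyphenol | COc1cccc(OC)c1O
F2 | step 5 | 2-(benzyloxy)-1,3-dimethoxybenzene | COc1cccc(OC)c1OCc1ccccc1
F3 | step 5 | 3-(benzyloxy)-1,5-dibromo-2,4-dimethoxybenzene | COc1c(Br)cc(Br)c(OC)c1OCc1ccccc1
F4 | step 5 | 3-(benzyloxy)-5-bromo-2,4-dimethoxyphenol | COc1c(O)cc(Br)c(OC)c1OCc1ccccc1
F5 | step 3 | 3-hydroxy-2,4-dimethoxycyclobut-2-en-1-one (racemic) | O=C1C(OC)=C(O)C1OC
F6 | step 6 | 3-(benzyloxy)-1,2,4-trimethoxy-5-(methoxymethoxy)benzene | COCOc1cc(OC)c(OC)c(OCc2ccccc2)c1OC
F7 | step 6 | 1-[4-(benzyloxy)-3,5,6-trimethoxy-2-(methoxymethoxy)phenyl]ethan-1-one | CC(=O)c1c(OCOC)c(OC)c(OCc2ccccc2)c(OC)c1OC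
F8 | step 8 | 3,4-dimethoxybenzoyl chloride | COc1ccc(C(Cl)=O)cc1OC
F9 | step 8 | 2-acetyl-5-(benzyloxy)-3,4,6-trimethoxyphenyl 3,4-dimethoxybenzoate | COc1ccc(C(=O)Oc2c(C(C)=O)c(OC)c(OC)c(OCc3ccccc3)c2OC)cc1OC
F10 | step 8 | 1-[4-(benzyloxy)-2-hydroxy-3,5,6-trimethoxyphenyl]-3-(3,4-dimethoxyphenyl)propane-1,3-dione | COc1ccc(C(=O)CC(=O)c2c(O)c(OC)c(OCc3ccccc3)c(OC)c2OC)cc1OC
A1 | alternative 1 | 7-(benzyloxy)-2-(3,4-dimethoxyphenyl)-5,6,8-trimethoxy-4H-chromen-4-one | COc1ccc(-c2cc(=O)c3c(OC)c(OC)c(OCc4ccccc4)c(OC)c3o2)cc1OC
A2 | alternative 1 | 5-(benzyloxy)-3,4,6-trimethoxy-2-[(triphenyl-λ5-phosphanylidene)acetyl]phenyl 3,4-dimethoxybenzoate | COc1ccc(C(=O)Oc2c(C(=O)C=P(c3ccccc3)(c4ccccc4)c5ccccc5)c(OC)c(OC)c(OCc6ccccc6)c2OC)cc1OC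
A3 | alternative 2 | 7-(benzyloxy)-3-chloro-2-(3,4-dimethoxyphenyl)-5,6,8-trimethoxy-4H-chromen-4-one | COc1ccc(-c2oc3c(OC)c(OCc4ccccc4)c(OC)c(OC)c3c(=O)c2Cl)cc1OC
A4 | alternative 2 | {[6-(benzyloxy)-2-(3,4-dimethoxyphenyl)-4,5,7-trimethoxy-1-benzofuran-3-yl]oxy}(tert-butyl)dimethylsilane | COc1ccc(-c2oc3c(OC)c(OCc4ccccc4)c(OC)c(OC)c3c2O[Si](C)(C)C(C)(C)C)cc1OC
A5 | alternative 2 | 6-(benzyloxy)-2-(3,4-dimethoxyphenyl)-4,5,7-trimethoxy-1-benzofuran-3(2H)-one (racemic) | COc1ccc(C2Oc3c(OC)c(OCc4ccccc4)c(OC)c(OC)c3C2=O)cc1OC
A6 | alternative 3 | 7-(benzyloxy)-5-bromo-2-(3,4-dimethoxyphenyl)-6,8-dimethoxy-4H-chromen-4-one | COc1ccc(-c2cc(=O)c3c(Br)c(OC)c(OCc4ccccc4)c(OC)c3o2)cc1OC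
A7 | alternative 3 | 1-[4-(benzyloxy)-2,6-dibromo-3,5-dimethoxyphenyl]-3-(3,4-dimethoxyphenyl)propane-1,3-dione | COc1ccc(C(=O)CC(=O)c2c(Br)c(OC)c(OCc3ccccc3)c(OC)c2Br)cc1OC
A8 | alternative 3 | 4-hydroxy-3,5-dimethoxybenzoic acid (syringic acid) | COc1cc(C(=O)O)cc(OC)c1O
A9 | alternative 3 | 1-(3,4-dimethoxyphenyl)ethan-1-one | CC(=O)c1ccc(OC)c(OC)c1
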